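**Strategy.** Atoms are numbered as they occur in the target SMILES. The plan rests on cutting C3–C4 of the nine-membered ring: the exocyclic methylene C1=C2 flanked by that bond is the signature of a [3,3] shift of a 2-methyleneallyl ester. An Ireland–Claisen contraction of an eleven-membered lactone (C4–C(=O)–O–C1, C2=C3 terminal) therefore forms C3–C4, closes the carbocycle and sets the C2=C1 olefin in one operation; the extra C4 carboxyl is then removed. The lactone arises from a seco acid joining a caryophyllene-derived trans-cyclobutane carrying a 2-(hydroxymethyl)vinyl group to a pyran–trione core made by enamine-catalysed Michael addition and axial C14 methylation.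

Key step: step 17

Remark: atom labels used below (C1 exocyclic CH2; C5, C6 pyran CH; O13; C14 = C(Me)–O; C18, C19 cyclobutane CH) are positions in the target SMILES.
Remark: the peroxidic species of the ozonolysis are a mixture and are not numbered; C14 of 16, 18 and 19 and C4 of 24–27 are left undefined because these centres are set or erased later.
Remark: 11, 15 and (R)-α,α-diphenylprolinol trimethylsilyl ether are taken as purchasable.

**Cyclobutane fragment**

Step 1
Reactants: 1 (−)-β-caryophyllene
Product: 2 4-[(1S,2R)-3,3-dimethyl-2-(3-oxobutyl)cyclobutyl]-4-oxobutanal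
Conditions: O3, CH2Cl2/MeOH, −78 °C; then Me2S, −78 °C → rt
Reagents that add atoms: ozone, [O-][O+]=O
Why: Exhaustive ozonolysis cleaves both the trisubstituted ring alkene and the exocyclic methylene and the reductive work-up stops at the keto aldehyde; the ketone-bearing ring carbon is epimerisable but already trans, the stable arrangement.

Step 2
Reactants: 2 4-[(1S,2R)-3,3-dimethyl-2-(3-oxobutyl)cyclobutyl]-4-oxobutanal
Product: 3 4-[(1R,4S)-4-(furan-2-yl)-2,2-dimethylcyclobutyl]butan-2-one
Conditions: p-TsOH·H2O (5 mol%), PhMe, 4 Å MS, 80 °C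
Reagents that add atoms: none
Why: Paal–Knorr furan synthesis, in which the 1,4-keto aldehyde cyclodehydrates much faster than any aldol path, since the remote methyl ketone could only close a strained trans-fused ring.

Step 3
Reactants: 3 4-[(1R,4S)-4-(furan-2-yl)-2,2-dimethylcyclobutyl]butan-2-one
Product: 4 (1S,2R)-3,3-dimethyl-2-(3-oxobutyl)cyclobutane-1-carboxylic acid
Conditions: RuCl3·xH2O (5 mol%), NaIO4, EtOAc/MeCN/H2O, rt
Reagents that add atoms: sodium periodate, [Na+].[O-]I(=O)(=O)=O
Why: RuO4 oxidation degrades the electron-rich furan to the carboxylic acid it masks, while the ketone and the saturated ring are inert and the acid-bearing carbon keeps its trans configuration.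

Step 4
Reactants: 4 (1S,2R)-3,3-dimethyl-2-(3-oxobutyl)cyclobutane-1-carboxylic acid
Product: 5 (1S,2R)-2-(2-acetoxyethyl)-3,3-dimethylcyclobutane-1-carboxylic acid
Conditions: mCPBA, TFA (1 equiv), CH2Cl2, rt
Reagents that add atoms: mCPBA, OOC(=O)c1cccc(Cl)c1
Why: Baeyer–Villiger oxidation in which the primary alkyl group migrates in preference to methyl, so the acetyl carbon becomes an acetate; no alkene is present at this stage.

Step 5
Reactants: 5 (1S,2R)-2-(2-acetoxyethyl)-3,3-dimethylcyclobutane-1-carboxylic acid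
Product: 6 1-[(1S,2R)-2-(2-hydroxyethyl)-3,3-dimethylcyclobutyl]ethan-1-one
Conditions: MeLi (5 equiv), THF, −78 → 0 °C; inverse quench into aq. NH4Cl
Reagents that add atoms: methyllithium, [Li]C
Why: Ketone synthesis from a lithium carboxylate, where one methyllithium adds to give a gem-dialkoxide that releases the methyl ketone only on quench, while the same reagent cleaves the acetate to the primary alkoxide.

Step 6
Reactants: 6 1-[(1S,2R)-2-(2-hydroxyethyl)-3,3-dimethylcyclobutyl]ethan-1-one
Product: 7 2-[(1R,4S)-2,2-dimethyl-4-(prop-1-en-2-yl)cyclobutyl]ethan-1-ol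
Conditions: Ph3PCH3Br, KOtBu, THF, 0 °C → rt
Reagents that add atoms: methyltriphenylphosphonium bromide, C[P+](c1ccccc1)(c1ccccc1)c1ccccc1.[Br-]
Why: Wittig methylenation of the methyl ketone, any base-induced epimerisation next to the ketone converging on the trans-1,2-disubstituted cyclobutane already present.

Step 7
Reactants: 7 2-[(1R,4S)-2,2-dimethyl-4-(prop-1-en-2-yl)cyclobutyl]ethan-1-ol
Product: 8 (1R,4S)-1-(2-bromoethyl)-2,2-dimethyl-4-(prop-1-en-2-yl)cyclobutane
Conditions: CBr4, PPh3, CH2Cl2, 0 °C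
Reagents that add atoms: carbon tetrabromide, BrC(Br)(Br)Br
Why: Appel reaction, an SN2 displacement of the oxyphosphonium group by bromide at the unhindered primary carbon, to which the alkene is inert.

Step 8
Reactants: 8 (1R,4S)-1-(2-bromoethyl)-2,2-dimethyl-4-(prop-1-en-2-yl)cyclobutane
Product: 9 2-[(1S,2R)-2-(2-bromoethyl)-3,3-dimethylcyclobutyl]prop-2-en-1-ol
Conditions: SeO2 (cat.), t-BuOOH, CH2Cl2, rt
Reagents that add atoms: tert-butyl hydroperoxide, CC(C)(C)OO
Why: Selenium dioxide allylic oxidation (ene reaction then [2,3] shift) should hydroxylate the allylic methyl group, because the alternative ene reaction at the ring C–H would create a strained alkylidenecyclobutane.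

Step 9
Reactants: 9 2-[(1S,2R)-2-(2-bromoethyl)-3,3-dimethylcyclobutyl]prop-2-en-1-ol
Product: 10 (1R,4S)-1-(2-bromoethyl)-2,2-dimethyl-4-[3-(trityloxy)prop-1-en-2-yl]cyclobutane
Conditions: TrCl, Et3N, DMAP (cat.), CH2Cl2, rt
Reagents that add atoms: trityl chloride, ClC(c1ccccc1)(c1ccccc1)c1ccccc1
Why: Tritylation of the unhindered primary allylic alcohol gives an ether that should survive Grignard formation and the Ru oxidation but is removed by mild Lewis acid.

**Pyran–trione core and union**

Step 10
Reactants: 11 syncarpic acid; 12 isovaleraldehyde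
Product: 14 2,2,4,4-tetramethyl-6-(3-methylbutylidene)cyclohexane-1,3,5-trione, via Mannich base 13 (not isolated)
Conditions: piperidine, CH2Cl2, rt; then HCl (2 M in Et2O), rt
Reagents that add atoms: none
Why: Knoevenagel condensation run through the Mannich base, whose acid-induced loss of piperidine should give the alkylidene trione without the 2:1 bis-adduct; no stereocentre is formed and the two flanking carbonyls are equivalent.

Step 11
Reactants: 14 2,2,4,4-tetramethyl-6-(3-methylbutylidene)cyclohexane-1,3,5-trione; 15 tert-butyl 4-oxobutanoate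
Product: 16 tert-butyl 2-[(3S,4S)-2-hydroxy-4-isobutyl-6,6,8,8-tetramethyl-5,7-dioxo-3,4,5,6,7,8-hexahydro-2H-chromen-3-yl]acetate
Conditions: (R)-α,α-diphenylprolinol TMS ether (20 mol%), PhCO2H (20 mol%), PhMe, 0 °C
Reagents that add atoms: none
Why: Diarylprolinol silyl ether enamine catalysis (Michael addition then hemiacetal closure, a formal inverse-demand oxa-Diels–Alder), in which the (R)-catalyst shields one face of the E-enamine and fixes C5 as S, the usual syn topicity fixes C6 as S (3,4-trans lactol), and the anomeric centre is an inconsequential mixture.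

Step 12
Reactants: 10 (1R,4S)-1-(2-bromoethyl)-2,2-dimethyl-4-[3-(trityloxy)prop-1-en-2-yl]cyclobutane; 16 tert-butyl 2-[(3S,4S)-2-hydroxy-4-isobutyl-6,6,8,8-tetramethyl-5,7-dioxo-3,4,5,6,7,8-hexahydro-2H-chromen-3-yl]acetate
Product: 18 tert-butyl (3S,4S)-3-{1-hydroxy-3-[(1R,4S)-2,2-dimethyl-4-(3-trityloxyprop-1-en-2-yl)cyclobutyl]propyl}-4-(2-hydroxy-3,3,5,5-tetramethyl-4,6-dioxocyclohex-1-en-1-yl)-6-methylheptanoate, via Grignard reagent 17 (not isolated)
Conditions: 10, Mg, THF, rt; 16, LiHMDS (1.0 equiv), THF, −78 °C; then the Grignard solution, −78 → −40 °C; aq. NH4Cl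
Reagents that add atoms: none
Why: Grignard addition to the aldehyde unmasked from the lithium lactolate, whose ring-opened form carries the trione as an unreactive enolate; the tert-butyl ester is inert at −78 °C and resists lactonisation by the new alkoxide, closure of the Grignard reagent onto its own alkene would need a trans-fused bicyclo[3.2.0]heptane, and the carbinol configuration (C14, unselective) is removed in the next step.

Step 13
Reactants: 18 the C14 carbinol of step 12
Product: 19 tert-butyl 2-[(3S,4S)-2-hydroxy-4-isobutyl-6,6,8,8-tetramethyl-5,7-dioxo-2-{2-[(1R,4S)-2,2-dimethyl-4-(3-trityloxyprop-1-en-2-yl)cyclobutyl]ethyl}-3,4,5,6,7,8-hexahydro-2H-chromen-3-yl]acetate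
Conditions: TPAP (5 mol%), NMO, 4 Å MS, CH2Cl2, rt
Reagents that add atoms: none
Why: Ley–Griffith oxidation of the secondary alcohol gives the ketone, which the enol oxygen traps as the six-membered hemiketal (C14 equilibrating); C5, now next to a masked ketone, stays in its thermodynamically preferred trans relationship to the isobutyl group.

Step 14
Reactants: 19 the C14 hemiketal of step 13
Product: 20 cis-fused ketal γ-lactone (C14–O–C(=O)–C4H2 closed on the pyran; free 2-(hydroxymethyl)vinyl group; 5S,6S,18R,19S)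
Conditions: ZnBr2 (6 equiv), CH2Cl2, 4 Å MS, rt; aq. NaHCO3
Reagents that add atoms: none
Why: Zinc bromide cleaves tert-butyl esters and trityl ethers under aprotic conditions and the freed carboxyl should capture the hemiketal carbon as a cis-fused γ-lactone (an acyloxy ketal), so that no strong protic acid meets the alkene and no ionisable tertiary pyran ether exists yet.

Step 15
Reactants: 20 the ketal γ-lactone of step 14
Product: 21 2-[(2R,3S,4S)-2-{2-[(1R,4S)-4-(3-hydroxyprop-1-en-2-yl)-2,2-dimethylcyclobutyl]ethyl}-4-isobutyl-2,6,6,8,8-pentamethyl-5,7-dioxo-3,4,5,6,7,8-hexahydro-2H-chromen-3-yl]acetic acid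
Conditions: AlMe3 (6 equiv), CH2Cl2, −78 → 0 °C; Rochelle salt work-up
Reagents that add atoms: trimethylaluminium, C[Al](C)C
Why: Lewis-acid substitution of an acyloxy ketal by trimethylaluminium (C-glycosidation-type methylation), in which ionisation gives the C14 oxocarbenium ion pair and methyl should be transferred axially from the aluminium carboxylate held on the face of the C5 arm, anti to the C6 isobutyl group, so that methyl ends cis to C4 and the long chain equatorial (14R).

**Macrocycle, key step, endgame**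

Step 16
Reactants: 21 the seco hydroxy acid of step 15
Product: 23 eleven-membered 2-methyleneallyl macrolactone (ester O on C1; lactone carbonyl on C4; 5S,6S,14R,18R,19S), via mixed anhydride 22 (not isolated)
Conditions: 2,4,6-Cl3C6H2COCl, Et3N, THF, rt; then slow addition to DMAP, PhMe (1 mM), 80 °C
Reagents that add atoms: none
Why: Yamaguchi macrolactonisation, in which the mixed anhydride is activated by DMAP and closed by the primary allylic alcohol under high dilution, the trans-cyclobutane and the trans C5/C14 substituents pre-organising the eleven-membered ring.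

Step 17
Reactants: 23 the eleven-membered macrolactone of step 16
Product: 26 C4-carboxy tomentodione A (C4 epimers), via silyl ketene acetal 24 (not isolated), via silyl ester 25 (not isolated)
Conditions: LiHMDS, TMSCl/Et3N, THF, −78 °C; then PhMe, 100 °C; then aq. MeOH/NH4Cl
Reagents that add atoms: none
Why: LiHMDS with TMSCl present can enolise only the lactone C4–H2 (the trione ring has no α-hydrogen and C6–H is not acidified), giving ketene acetal 24, in which O–C1–C2=C3 and C4=C(OSi) are the two halves of a [3,3] array. On heating, C3 bonds to C4 while O–C1 breaks, which turns the eleven-membered lactone into the nine-membered carbocycle C2–C3–C4–C5–C14–C16–C17–C18–C19 (closure by a transannular sigmatropic shift through a boat-like array, a net three-atom ring contraction) and leaves C2=C1 as the exocyclic methylene and C4 as a silyl carboxylate. The closest known reaction type is the Ireland–Claisen ring contraction of macrocyclic allylic and 2-methyleneallyl lactones to carbocycles, nine-membered products being at its demanding end. The only new stereocentre, C4, is set by the ring-imposed ketene acetal geometry and the boat transition state, and its configuration does not matter because the carboxyl is removed in step 18. The step needs chemoselective enolisation and a productive transannular conformation: the first is secured by the absence of other acidic C–H bonds, the second by the trans-cyclobutane and the trans-diequatorial C5/C14 pyran substituents, which hold both ends of the array on the same side. Mild hydrolytic work-up then cleaves silyl ester 25 to acid 26.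

Step 18
Reactants: 26 C4-carboxy tomentodione A
Product: 28 tomentodione A, via Barton ester 27 (not isolated)
Conditions: N-hydroxypyridine-2-thione, DCC, DMAP (cat.), CH2Cl2, rt, dark; then Bu3SnH, AIBN (cat.), PhH, 80 °C
Reagents that add atoms: none
Why: Barton reductive decarboxylation, in which the thiohydroxamate ester fragments to the secondary C4 radical that concentrated tributyltin hydride should reduce faster than homoallyl rearrangement, erasing the C4 stereocentre and leaving all other centres untouched.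

**Compound list**

1 | (−)-β-caryophyllene | C/C1=C\CCC(=C)[C@H]2CC(C)(C)[C@@H]2CC1 | starting material
2 | 4-[(1S,2R)-3,3-dimethyl-2-(3-oxobutyl)cyclobutyl]-4-oxobutanal | O=CCCC(=O)[C@H]1CC(C)(C)[C@@H]1CCC(C)=O | intermediate
3 | 4-[(1R,4S)-4-(furan-2-yl)-2,2-dimethylcyclobutyl]butan-2-one | c1coc(c1)[C@H]2CC(C)(C)[C@@H]2CCC(C)=O | intermediate
4 | (1S,2R)-3,3-dimethyl-2-(3-oxobutyl)cyclobutane-1-carboxylic acid | OC(=O)[C@H]1CC(C)(C)[C@@H]1CCC(C)=O | intermediate
5 | (1S,2R)-2-(2-acetoxyethyl)-3,3-dimethylcyclobutane-1-carboxylic acid | OC(=O)[C@H]1CC(C)(C)[C@@H]1CCOC(C)=O | intermediate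
6 | 1-[(1S,2R)-2-(2-hydroxyethyl)-3,3-dimethylcyclobutyl]ethan-1-one | CC(=O)[C@H]1CC(C)(C)[C@@H]1CCO | intermediate
7 | 2-[(1R,4S)-2,2-dimethyl-4-(prop-1-en-2-yl)cyclobutyl]ethan-1-ol | CC(=C)[C@H]1CC(C)(C)[C@@H]1CCO | intermediate
8 | (1R,4S)-1-(2-bromoethyl)-2,2-dimethyl-4-(prop-1-en-2-yl)cyclobutane | CC(=C)[C@H]1CC(C)(C)[C@@H]1CCBr | intermediate
9 | 2-[(1S,2R)-2-(2-bromoethyl)-3,3-dimethylcyclobutyl]prop-2-en-1-ol | OCC(=C)[C@H]1CC(C)(C)[C@@H]1CCBr | intermediate
10 | (1R,4S)-1-(2-bromoethyl)-2,2-dimethyl-4-[3-(trityloxy)prop-1-en-2-yl]cyclobutane | C=C(COC(c1ccccc1)(c1ccccc1)c1ccccc1)[C@H]2CC(C)(C)[C@@H]2CCBr | intermediate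
11 | syncarpic acid (2,2,4,4-tetramethylcyclohexane-1,3,5-trione) | CC1(C)C(=O)CC(=O)C(C)(C)C1=O | starting material
12 | isovaleraldehyde | CC(C)CC=O | starting material
13 | Mannich base, 2-[3-methyl-1-(piperidin-1-yl)butyl]syncarpic acid (enol form) | CC(C)CC(N1CCCCC1)C1=C(O)C(C)(C)C(=O)C(C)(C)C1=O | intermediate
14 | 2,2,4,4-tetramethyl-6-(3-methylbutylidene)cyclohexane-1,3,5-trione | CC(C)CC=C1C(=O)C(C)(C)C(=O)C(C)(C)C1=O | intermediate
15 | tert-butyl 4-oxobutanoate | CC(C)(C)OC(=O)CCC=O | starting material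
16 | tert-butyl 2-[(3S,4S)-2-hydroxy-4-isobutyl-6,6,8,8-tetramethyl-5,7-dioxo-3,4,5,6,7,8-hexahydro-2H-chromen-3-yl]acetate (lactol, anomers) | CC(C)(C)OC(=O)C[C@H]1[C@H](CC(C)C)C2=C(OC1O)C(C)(C)C(=O)C(C)(C)C2=O | intermediate
17 | {2-[(1R,4S)-2,2-dimethyl-4-(3-trityloxyprop-1-en-2-yl)cyclobutyl]ethyl}magnesium bromide | Br[Mg]CC[C@@H]1[C@@H](C(=C)COC(c2ccccc2)(c2ccccc2)c2ccccc2)CC1(C)C | intermediate
18 | tert-butyl (3S,4S)-3-{1-hydroxy-3-[(1R,4S)-2,2-dimethyl-4-(3-trityloxyprop-1-en-2-yl)cyclobutyl]propyl}-4-(2-hydroxy-3,3,5,5-tetramethyl-4,6-dioxocyclohex-1-en-1-yl)-6-methylheptanoate (carbinol epimers) | CC(C)(C)OC(=O)C[C@H](C(O)CC[C@@H]1[C@@H](C(=C)COC(c2ccccc2)(c2ccccc2)c2ccccc2)CC1(C)C)[C@H](CC(C)C)C1=C(O)C(C)(C)C(=O)C(C)(C)C1=O | intermediate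
19 | tert-butyl 2-[(3S,4S)-2-hydroxy-4-isobutyl-6,6,8,8-tetramethyl-5,7-dioxo-2-{2-[(1R,4S)-2,2-dimethyl-4-(3-trityloxyprop-1-en-2-yl)cyclobutyl]ethyl}-3,4,5,6,7,8-hexahydro-2H-chromen-3-yl]acetate (hemiketal, C14 equilibrating) | CC(C)(C)OC(=O)C[C@H]1[C@H](CC(C)C)C2=C(OC1(O)CC[C@@H]1[C@@H](C(=C)COC(c3ccccc3)(c3ccccc3)c3ccccc3)CC1(C)C)C(C)(C)C(=O)C(C)(C)C2=O | intermediate
20 | cis-fused ketal γ-lactone (C14–O–C(=O)–C4H2 on the pyran), free allylic alcohol | O=C1C[C@H]2[C@H](CC(C)C)C3=C(O[C@]2(O1)CC[C@@H]1[C@@H](C(=C)CO)CC1(C)C)C(C)(C)C(=O)C(C)(C)C3=O | intermediate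
21 | 2-[(2R,3S,4S)-2-{2-[(1R,4S)-4-(3-hydroxyprop-1-en-2-yl)-2,2-dimethylcyclobutyl]ethyl}-4-isobutyl-2,6,6,8,8-pentamethyl-5,7-dioxo-3,4,5,6,7,8-hexahydro-2H-chromen-3-yl]acetic acid (seco acid) | OC(=O)C[C@H]1[C@H](CC(C)C)C2=C(O[C@]1(C)CC[C@@H]1[C@@H](C(=C)CO)CC1(C)C)C(C)(C)C(=O)C(C)(C)C2=O | intermediate
22 | mixed 2,4,6-trichlorobenzoic anhydride of 21 | O=C(OC(=O)C[C@H]1[C@H](CC(C)C)C2=C(O[C@]1(C)CC[C@@H]1[C@@H](C(=C)CO)CC1(C)C)C(C)(C)C(=O)C(C)(C)C2=O)c1c(Cl)cc(Cl)cc1Cl | intermediate
23 | eleven-membered 2-methyleneallyl macrolactone of 21 | C=C1COC(=O)C[C@H]2[C@H](CC(C)C)C3=C(O[C@]2(C)CC[C@@H]2[C@@H]1CC2(C)C)C(C)(C)C(=O)C(C)(C)C3=O | intermediate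
24 | trimethylsilyl ketene acetal of 23 | C=C1COC(O[Si](C)(C)C)=C[C@H]2[C@H](CC(C)C)C3=C(O[C@]2(C)CC[C@@H]2[C@@H]1CC2(C)C)C(C)(C)C(=O)C(C)(C)C3=O | intermediate
25 | trimethylsilyl ester of 26 | C=C1CC(C(=O)O[Si](C)(C)C)[C@H]2[C@H](CC(C)C)C3=C(O[C@]2(C)CC[C@@H]2[C@@H]1CC2(C)C)C(C)(C)C(=O)C(C)(C)C3=O | intermediate
26 | C4-carboxy tomentodione A (C4 epimers) | C=C1CC(C(=O)O)[C@H]2[C@H](CC(C)C)C3=C(O[C@]2(C)CC[C@@H]2[C@@H]1CC2(C)C)C(C)(C)C(=O)C(C)(C)C3=O | intermediate
27 | Barton ester (N-acyloxypyridine-2-thione) of 26 | C=C1CC(C(=O)ON2C=CC=CC2=S)[C@H]2[C@H](CC(C)C)C3=C(O[C@]2(C)CC[C@@H]2[C@@H]1CC2(C)C)C(C)(C)C(=O)C(C)(C)C3=O | intermediate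
28 | tomentodione A | C=C1CC[C@H]2[C@H](CC(C)C)C3=C(O[C@]2(C)CC[C@@H]2[C@@H]1CC2(C)C)C(C)(C)C(=O)C(C)(C)C3=O | target

**Count.** Total steps: 18. Longest linear sequence: 16 (steps 1–9, then 12–18).

**Steps most likely to fail**

1. Step 17. The silyl ketene acetal may not reach the boat-like transannular geometry before it is consumed by other paths (ring opening through a ketene, C-silylation), so that the [3,3] shift does not compete. Fallback, from 21 back to 26: the same C–C bond is made by intramolecular enolate alkylation, which gives the same connectivity by either SN2 or SN2′ attack because the allyl unit is constitutionally symmetric. Seco acid 21 is esterified with TMSCHN2 to the hydroxy methyl ester F1, which CBr4/PPh3 converts into the allylic bromide F2. KHMDS in THF under high dilution should then close the nine-membered methyl ester F3, and Me3SnOH or LiOH hydrolysis returns acid 26.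

2. Step 15. Methyl transfer to the C14 oxocarbenium ion may go to the wrong face, or proton loss to a 4H-pyran may compete. Fallback, from 16 (with Grignard reagent 17 from 10) back to 21: the order in which the two C14 substituents arrive is reversed, so that the substituent brought by the nucleophile takes the face that methyl took before and the opposite C14 epimer results. Lactol 16 is deprotonated with LiHMDS and treated with MeMgBr to give the methyl carbinol F4. TPAP/NMO oxidises it to the methyl hemiketal F5, and ZnBr2 closes the methyl ketal lactone F6. Grignard reagent 17 is transmetalated with ZnBr2 to the alkylzinc bromide F7. F6 and F7 with TMSOTf in CH2Cl2 at −78 °C should give the C14-alkylated trityl ether acid F8, and brief ZnBr2 or formic acid detritylation returns 21.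

3. Step 16. Intermolecular acylation to diolide and oligomers may outrun closure of the strained eleven-membered ring. Fallback, from 21 back to 23: the roles of the two ends are exchanged, with the carboxylate acting as nucleophile on an allylic bromide. 21 is mesylated (MsCl, Et3N) and treated with LiBr, the mixed anhydride being hydrolysed on aqueous work-up, to give the bromo acid F9. Cs2CO3 in DMF under high dilution at 40 °C should then close macrolactone 23.

**Further compounds**

F1 | step 17 | methyl ester of seco acid 21 | COC(=O)C[C@H]1[C@H](CC(C)C)C2=C(O[C@]1(C)CC[C@@H]1[C@@H](C(=C)CO)CC1(C)C)C(C)(C)C(=O)C(C)(C)C2=O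
F2 | step 17 | allylic bromide of F1 | COC(=O)C[C@H]1[C@H](CC(C)C)C2=C(O[C@]1(C)CC[C@@H]1[C@@H](C(=C)CBr)CC1(C)C)C(C)(C)C(=O)C(C)(C)C2=O
F3 | step 17 | methyl ester of 26 (C4 epimers) | C=C1CC(C(=O)OC)[C@H]2[C@H](CC(C)C)C3=C(O[C@]2(C)CC[C@@H]2[C@@H]1CC2(C)C)C(C)(C)C(=O)C(C)(C)C3=O
F4 | step 15 | tert-butyl (3S,4S)-3-(1-hydroxyethyl)-4-(2-hydroxy-3,3,5,5-tetramethyl-4,6-dioxocyclohex-1-en-1-yl)-6-methylheptanoate | CC(C)(C)OC(=O)C[C@H](C(C)O)[C@H](CC(C)C)C1=C(O)C(C)(C)C(=O)C(C)(C)C1=O
F5 | step 15 | 2-methyl hemiketal tert-butyl ester | CC(C)(C)OC(=O)C[C@H]1[C@H](CC(C)C)C2=C(OC1(C)O)C(C)(C)C(=O)C(C)(C)C2=O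
F6 | step 15 | cis-fused 2-methyl ketal γ-lactone | O=C1C[C@H]2[C@H](CC(C)C)C3=C(O[C@@]2(C)O1)C(C)(C)C(=O)C(C)(C)C3=O
F7 | step 15 | {2-[(1R,4S)-2,2-dimethyl-4-(3-trityloxyprop-1-en-2-yl)cyclobutyl]ethyl}zinc bromide | Br[Zn]CC[C@@H]1[C@@H](C(=C)COC(c2ccccc2)(c2ccccc2)c2ccccc2)CC1(C)C
F8 | step 15 | trityl ether of seco acid 21 | OC(=O)C[C@H]1[C@H](CC(C)C)C2=C(O[C@]1(C)CC[C@@H]1[C@@H](C(=C)COC(c3ccccc3)(c3ccccc3)c3ccccc3)CC1(C)C)C(C)(C)C(=O)C(C)(C)C2=O
F9 | step 16 | allylic bromide of seco acid 21 | OC(=O)C[C@H]1[C@H](CC(C)C)C2=C(O[C@]1(C)CC[C@@H]1[C@@H](C(=C)CBr)CC1(C)C)C(C)(C)C(=O)C(C)(C)C2=O
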